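## Analysis of the target

The target is a tricyclic C15 ketone with two (Z)-2-methylbut-2-enoate (angelate) esters. The ring carbons are numbered here C1–C11: C1 is the ketone carbon, C2=C3 the enone double bond (methyl on C3), C4 and C11 the cyclobutane CH groups at the ends of the enone bridge, C10 the quaternary cyclobutane carbon with a methyl group, C5 the fourth cyclobutane carbon, and C6 (CMe2), C7 (O-acyl), C8 (O-acyl), C9 (CH2) the chain from C5 to C10. This saturated skeleton with methyls on C3, C6 (two) and C10 is called longipinane below.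

The cyclobutane C4–C5–C11–C10 is bridged across both diagonals. C1–C2–C3 spans C11/C4 and gives the cyclohexenone ring C1–C2–C3–C4–C10–C11. C6–C7–C8–C9 spans C5/C10 and gives the seven-membered ring C4–C5–C6–C7–C8–C9–C10.

Of the six stereocentres, C4, C5, C10 and C11 are tied to each other by the two bridges. What is free is the sense of the cage and its relation to the trans-diol: the C8 oxygen is cis to C11 and C3 on the seven-membered ring, the C7 oxygen trans.

The angelates isomerise to tiglates with nucleophiles, base or acid and are Michael acceptors, so they go on last. A hydroxyl on C5 next to a C1 ketone would be a strained aldol that opens by retro-aldol. C7 is neopentylic.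

The hard points are the quaternary C10 shared by three rings, the C5–C6 bond between a cyclobutane CH and CMe2, and closing a four-membered ring inside a doubly bridged frame.

The strategy rests on the C4–C10 bond. It belongs to both the cyclohexenone and the seven-membered ring, with the C10 methyl and C4–H cis. Once the C5–C11 bond is opened, the six-membered ring is a cis-fused cyclohexene on a cycloheptanone, a Diels–Alder retron with C4=C10 as dienophile.

## Retrosynthetic reasoning

**Acyl C–O bonds.** Target 26 is cut at both ester bonds to diol 22 and angelic acid 23. The angelates survive none of the earlier chemistry (radicals, bromine, base), so esterification is the last step and must acylate the neopentylic C7 hydroxyl without Z→E isomerisation.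

**C2=C3 double bond.** Diol 22 comes from silyl ether 21, whose enone is traced through bromo ketone 20 to silyl enol ether 19. In the cage the C3 hydrogen lies on the face under the C10 methyl. A syn elimination from a C2 metal or selenium substituent would have to sit there, so an anti elimination from a C2 bromide on the open face is planned. C11 is a bridgehead, so C2 is the only position that can react.

**C8 benzyl ether and C5 hydrogen.** Alcohol 19 comes from benzyl ether 18, debenzylated before the reducible enone exists. The C5–H of 18 is traced to the tertiary hydroxyl of cyclobutanol 16 through oxalate 17. The C1 oxygen stays masked as the enol ether throughout, because a free C1 ketone beside the C5 hydroxyl would undo the ring.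

**C5–C11 bond.** Cyclobutanol 16 is cut between the carbinol carbon and C11 to ketone 15, the reverse of a Norrish–Yang photocyclisation. The cut is placed here because C11 is γ to the C5 carbonyl. In 15 the enol ether makes the C11 hydrogens allylic and leaves the other γ-carbon, C2, without an sp3 hydrogen. The forward step must out-run α-cleavage and interception of the excited ketone by the enol ether.

**C10–C11 and C3–C4 bonds (key disconnection).** Cycloadduct 15 is cut to cycloheptenone 12 and diene 14. This removes one ring, two C–C bonds and three stereocentres at once. The dienophile carries ten carbons with both oxygen stereocentres, the diene the other five. The forward reaction must form a quaternary carbon at a β,β-disubstituted enone and choose the enone face cis to the C8 ether.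

**Diene.** 14 is the kinetic silyl enol ether of pentenone 13.

**Seven-membered ring.** Enone 12 is opened at its C=C bond (C4=C10) to diene 11 by ring-closing metathesis, which tolerates both ethers and avoids base next to a β-alkoxy ketone. Vinyl ketone 11 comes from N-methoxy-N-methylamide 10, its silyl-free precursor 9 and ester 8.

**C6–C7 bond.** Ester 8 is cut between the carbinol carbon and the CMe2 carbon to aldehyde 5 and ketene acetal 6. A chelate between the aldehyde and the α-benzyloxy group sets C7 from C8 (syn), which is the trans-diol of the ring.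

**C8 stereocentre.** Aldehyde 5 comes from alcohol 4, ethers 3 and 2, and epoxide 1. The epoxide carbon becomes C8 and is never touched.

## Alternatives that were turned down

**Alternative 1:** Ring contraction to the cyclobutane.
- *Disconnection:* the four-membered ring is derived from the five-membered ring of a bicyclo[3.2.1]octane built by a [4+3] cycloaddition onto a five-membered diene.
- *Forward key step:* photolysis of diazo ketone A1 in methanol. A Wolff rearrangement shifts a bridgehead carbon onto the carbene carbon, and the ketene is trapped as ester A2.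
- *For:* the cyclobutane with its enone bridge is made early by a rearrangement that leaves no hydroxyl and has no regiochemical question. On this point it is stronger than the chosen route.
- *Against:* A2 is far from the target.
  - C10 has a hydrogen where the methyl must be.
  - The oxygen sits on the middle carbon of the three-carbon bridge (C2) and must be moved to C1.
  - The seven-membered ring and both oxygens are missing.
  - Closing that ring needs a C–C bond at the fully substituted carbon of the isopropylidene group (C6). A cationic closure would pass through a cyclobutyl cation at C5, and a radical closure would be an endo attack on a tetrasubstituted alkene.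
  - The sequence is racemic unless the [4+3] step is made enantioselective.
- *Comparison:* the chosen strategy brings C6–C9 with both oxygens and the absolute configuration in one fragment, and has the full carbon skeleton two steps after its key step.

**Alternative 2:** Reductive aldol onto a cyclobutanone.
- *Disconnection:* the C5–C6 bond is cut as an aldol bond.
- *Forward key step:* [(Ph3P)CuH]6 reduces the isopropenyl ketone of cyclobutanone A3 to a copper enolate. Its CMe2 carbon adds to the strained carbonyl and closes the seven-membered ring to aldol A4.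
- *For:* the route to the carbon skeleton is short, and the cyclobutanone is electrophilic. On step economy to the skeleton it is stronger.
- *Against:*
  - The new bond joins two fully substituted carbons in a medium-ring closure.
  - A4 has the same tertiary C5 hydroxyl to remove as the chosen route, but here β to the C7 ketone.
  - It has no oxygen at C8 or C1. C8 needs α-oxidation, C7 a reduction next to CMe2, and C1 an allylic oxidation. Two stereocentres are set late by the cage alone.
  - A3 is racemic as made.
- *Comparison:* the chosen strategy sets both carbinol centres in the first steps and reaches the C1 oxygen through the diene.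

**Alternative 3:** Nitrogen deletion from a bridged pyrrolidine.
- *Disconnection:* the C5–C11 bond, the same bond the chosen route closes by light, with a nitrogen atom inserted retrosynthetically.
- *Forward key step:* PhI(OAc)2 and ammonium carbamate turn pyrrolidine A5 into a 1,1-diazene. It loses N2 and the radical pair couples to cyclobutane A6.
- *For:* the coupling keeps configuration and leaves no C5 hydroxyl, so no deoxygenation is needed. On the cyclobutane closure it is stronger.
- *Against:*
  - A5 must come from a dipolar cycloaddition onto a β,β-disubstituted enone, which is as demanding as the chosen cycloaddition.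
  - The radical pair can fragment to two alkenes.
  - A6 still needs a Claisen closure of the six-membered ring, addition of the C3 methyl, and the same late C7/C8 oxygenation as alternative 2.
  - Absolute configuration needs an enantioselective cycloaddition.
- *Comparison:* the chosen strategy has the cyclohexenone carbons and both oxygens in place when the four-membered ring closes.

Key step: step 11

Assumption: the cycloaddition in step 11 is taken to be endo to the ring carbonyl, so 15–20 are drawn with the C3 methyl cis to C5. This centre is erased in step 17; for the exo epimer only the choice of elimination in steps 16 and 17 would change.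

## Route

Step 1
Reactants: 1 (S)-glycidyl trityl ether
Product: 2 (2S)-4-methyl-1-(triphenylmethoxy)pent-4-en-2-ol
Conditions: CH2=C(CH3)MgBr, CuI (10 mol %), THF, −30 → 0 °C; aq. NH4Cl
Reagents that add atoms: isopropenylmagnesium bromide, C=C(C)[Mg]Br
Why: Copper-catalysed SN2 opening of the terminal epoxide at its CH2 carbon; the stereocentre (later C8) is not involved.

Step 2
Reactants: 2 (2S)-4-methyl-1-(triphenylmethoxy)pent-4-en-2-ol
Product: 3 (2S)-2-(benzyloxy)-4-methylpent-4-en-1-yl triphenylmethyl ether
Conditions: NaH, BnBr, n-Bu4NI (cat.), THF/DMF, 0 °C → rt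
Reagents that add atoms: benzyl bromide, BrCc1ccccc1
Why: Williamson ether synthesis; benzyl is chosen because it chelates in step 5, withstands the Lewis acid of step 11 and does not absorb at 300 nm in step 12.

Step 3
Reactants: 3 (2S)-2-(benzyloxy)-4-methylpent-4-en-1-yl triphenylmethyl ether
Product: 4 (2S)-2-(benzyloxy)-4-methylpent-4-en-1-ol
Conditions: camphorsulfonic acid (10 mol %), MeOH/CH2Cl2, 0 °C → rt
Reagents that add atoms: none
Why: Acid-catalysed solvolysis of the trityl ether through the trityl cation; benzyl ether and 1,1-disubstituted alkene are inert under these mild conditions.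

Step 4
Reactants: 4 (2S)-2-(benzyloxy)-4-methylpent-4-en-1-ol
Product: 5 (2S)-2-(benzyloxy)-4-methylpent-4-enal
Conditions: Dess–Martin periodinane, CH2Cl2, 0 °C → rt; used crude
Reagents that add atoms: none
Why: Dess–Martin oxidation under near-neutral conditions, which should keep the α-alkoxy aldehyde from epimerising.

Step 5
Reactants: 5 (2S)-2-(benzyloxy)-4-methylpent-4-enal; 6 1-methoxy-2-methyl-1-(trimethylsilyloxy)prop-1-ene
Product: 8 methyl (3S,4S)-4-(benzyloxy)-3-hydroxy-2,2,6-trimethylhept-6-enoate, via O-trimethylsilyl aldol adduct 7 (not isolated)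
Conditions: MgBr2·OEt2 (3 equiv), CH2Cl2, −78 → −20 °C; then 1 M HCl, THF, 0 °C
Reagents that add atoms: none
Why: Chelation-controlled Mukaiyama aldol addition: magnesium bridges the aldehyde and benzyloxy oxygens and the ketene acetal attacks the face opposite the methallyl group, giving the 3,4-syn (3S,4S) product, which is the trans C7/C8 diol of the ring.

Step 6
Reactants: 8 methyl (3S,4S)-4-(benzyloxy)-3-hydroxy-2,2,6-trimethylhept-6-enoate
Product: 9 (3S,4S)-4-(benzyloxy)-3-hydroxy-N-methoxy-N,2,2,6-tetramethylhept-6-enamide
Conditions: MeNH(OMe)·HCl, AlMe3, CH2Cl2, 0 → 40 °C; Rochelle salt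
Reagents that add atoms: N,O-dimethylhydroxylamine hydrochloride, CNOC.Cl
Why: Aminolysis of the ester by an aluminium amide (Weinreb amide formation); the free β-hydroxyl binds aluminium and delivers the amide internally, which offsets the hindrance of the neopentyl ester.

Step 7
Reactants: 9 (3S,4S)-4-(benzyloxy)-3-hydroxy-N-methoxy-N,2,2,6-tetramethylhept-6-enamide
Product: 10 (3S,4S)-4-(benzyloxy)-3-[(tert-butyldimethylsilyl)oxy]-N-methoxy-N,2,2,6-tetramethylhept-6-enamide
Conditions: TBSOTf, 2,6-lutidine, CH2Cl2, −78 → 0 °C
Reagents that add atoms: tert-butyldimethylsilyl trifluoromethanesulfonate, CC(C)(C)[Si](C)(C)OS(=O)(=O)C(F)(F)F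
Why: Silylation of a hindered secondary alcohol with a silyl triflate; this bulky ether is the face-directing group of the key step.

Step 8
Reactants: 10 (3S,4S)-4-(benzyloxy)-3-[(tert-butyldimethylsilyl)oxy]-N-methoxy-N,2,2,6-tetramethylhept-6-enamide
Product: 11 (5S,6S)-6-(benzyloxy)-5-[(tert-butyldimethylsilyl)oxy]-4,4,8-trimethylnona-1,8-dien-3-one
Conditions: CH2=CHMgBr (3 equiv), THF, 0 °C → rt; poured into cold 1 M HCl
Reagents that add atoms: vinylmagnesium bromide, C=C[Mg]Br
Why: Weinreb ketone synthesis: the amide takes up one equivalent of Grignard reagent and releases the ketone only on work-up; the acidic quench keeps the liberated amine from adding to the vinyl ketone.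

Step 9
Reactants: 11 (5S,6S)-6-(benzyloxy)-5-[(tert-butyldimethylsilyl)oxy]-4,4,8-trimethylnona-1,8-dien-3-one
Product: 12 (5S,6S)-5-(benzyloxy)-6-[(tert-butyldimethylsilyl)oxy]-3,7,7-trimethylcyclohept-2-en-1-one
Conditions: second-generation Hoveyda–Grubbs catalyst (5–10 mol %), toluene (0.005 M), 80 °C, argon sparge
Reagents that add atoms: none
Why: Ring-closing metathesis; the gem-dimethyl group (Thorpe–Ingold effect) favours closure and loss of ethene drives formation of the trisubstituted enone.

Step 10
Reactants: 13 (E)-pent-3-en-2-one
Product: 14 (E)-2-[(tert-butyldimethylsilyl)oxy]penta-1,3-diene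
Conditions: TBSOTf, Et3N, Et2O, 0 °C
Reagents that add atoms: tert-butyldimethylsilyl trifluoromethanesulfonate, CC(C)(C)[Si](C)(C)OS(=O)(=O)C(F)(F)F
Why: Soft enolisation with silyl triflate and amine: kinetic deprotonation at the methyl group gives the cross-conjugated 2-silyloxy diene and leaves the (E) double bond untouched.

Step 11
Reactants: 12 (5S,6S)-5-(benzyloxy)-6-[(tert-butyldimethylsilyl)oxy]-3,7,7-trimethylcyclohept-2-en-1-one; 14 (E)-2-[(tert-butyldimethylsilyl)oxy]penta-1,3-diene
Product: 15 cis-fused cycloadduct (bicyclo[5.4.0]undecenone; target numbering: cyclohexene C10–C11–C1=C2–C3–C4 fused at C4–C10 to the cycloheptanone, C5 ketone, C1 silyl enol ether, C7 silyl ether, C8 benzyl ether; C10–CH3, C4–H and C7–O on one face of the seven-membered ring, C8–O, C11 and C3 on the other; C3–CH3 cis to C5)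
Conditions: EtAlCl2 (2.5 equiv), 14 (4 equiv), toluene/CH2Cl2, −78 → −30 °C; Et3N, then aq. NaHCO3
Reagents that add atoms: none
Why: EtAlCl2 binds the enone oxygen on the side away from C6, and the diene adds in a concerted but asynchronous Lewis acid-promoted Diels–Alder reaction: its CH2 terminus, the carbon with the largest HOMO coefficient of a 2-silyloxy diene, bonds first to the β-carbon C10 and the CH(CH3) terminus then to the α-carbon C4. The closest known reaction type is the Lewis acid-promoted cycloaddition of 2-silyloxy-1,3-dienes to β-substituted cycloalkenones, including cases that create a quaternary ring-fusion carbon. The cyclohexene ring C10–C11–C1–C2–C3–C4 closes by a [4+2] addition that is suprafacial on both partners, so the C10 methyl and C4–H are cis and the fusion is cis. C10 and C4 are set together by the face of 12 that is attacked: in the chair with both ethers equatorial (an axial C8 ether would meet the axial C6 methyl) the axial C6 methyl and the C7 silyloxy group cover one face of C4=C10, so the diene is expected on the other, cis to the benzyloxy group; in the other chair the axial silyloxy group again covers its own face. C3 follows from the endo orientation of the diene under the ring carbonyl (methyl cis to C5) and is removed in step 17. Regiochemistry is fixed by polarity and is not at risk; the selectivity the step needs is the facial one, which rests on the C7 silyl ether and the C6 gem-dimethyl group, with a slim benzyl ether on the attacked side. The product keeps the silyl enol ether at C1=C2, which marks C1 as the later ketone, leaves C2 without an sp3 hydrogen and makes the C11 hydrogens allylic for step 12.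

Step 12
Reactants: 15 cis-fused cycloadduct
Product: 16 8-(benzyloxy)-1,7-bis[(tert-butyldimethylsilyl)oxy]longipin-1-en-5-ol (cage configured as in the target; C3–CH3 on the side of the C5 bridge)
Conditions: hν (medium-pressure Hg lamp, Pyrex, λ > 300 nm), degassed benzene/t-BuOH 9:1 (0.005 M), pyridine (1 equiv), 15 °C
Reagents that add atoms: none
Why: Norrish–Yang photocyclisation: n→π* excitation of the C5 ketone, transfer of the axial allylic hydrogen of C11 (γ position) to oxygen through a six-membered transition state and coupling of the radical centres at C5 and C11 give the cyclobutanol; C2 is sp2 with no hydrogen to give, and the seven-membered ring holds the C5 orbital in the C4–C5–C11 plane, so bonding at the other allyl terminus C2 is not expected. Cleavage of the C4–C10 bond instead of closure would put two (E) double bonds into an eleven-membered ring, and the configurations at C5 and C11 are dictated by the bridges.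

Step 13
Reactants: 16 8-(benzyloxy)-1,7-bis[(tert-butyldimethylsilyl)oxy]longipin-1-en-5-ol
Product: 17 methyl 8-(benzyloxy)-1,7-bis[(tert-butyldimethylsilyl)oxy]longipin-1-en-5-yl oxalate
Conditions: ClC(O)CO2Me, DMAP, pyridine, CH2Cl2, 0 °C → rt
Reagents that add atoms: methyl chlorooxoacetate, COC(=O)C(=O)Cl
Why: Acylation of the tertiary cyclobutanol by a small, very electrophilic acid chloride under nucleophilic catalysis; the amine base keeps the silyl enol ether intact, which must not hydrolyse while the C5 oxygen is present (a β-hydroxy ketone would open by retro-aldol).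

Step 14
Reactants: 17 methyl 8-(benzyloxy)-1,7-bis[(tert-butyldimethylsilyl)oxy]longipin-1-en-5-yl oxalate
Product: 18 8-(benzyloxy)-1,7-bis[(tert-butyldimethylsilyl)oxy]longipin-1-ene
Conditions: Bu3SnH, AIBN (cat.), toluene, 110 °C, slow addition
Reagents that add atoms: none
Why: Radical deoxygenation of a tertiary oxalate ester with Bu3SnH (a Barton–McCombie-type chain): the stannyl radical adds to the oxalate, C5–O scission leaves a radical centre at C5, and hydrogen is delivered to its only open face because the C6–C9 bridge holds the other.

Step 15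
Reactants: 18 8-(benzyloxy)-1,7-bis[(tert-butyldimethylsilyl)oxy]longipin-1-ene
Product: 19 1,7-bis[(tert-butyldimethylsilyl)oxy]longipin-1-en-8-ol
Conditions: lithium 4,4′-di-tert-butylbiphenylide (LiDBB), THF, −78 °C; aq. NH4Cl
Reagents that add atoms: none
Why: Reductive cleavage of the benzyl ether by an arene radical anion (dissolving-metal-type debenzylation); silyl ether and silyl enol ether are inert, and it is done here because the later enone would be reduced.

Step 16
Reactants: 19 1,7-bis[(tert-butyldimethylsilyl)oxy]longipin-1-en-8-ol
Product: 20 2-bromo-7-[(tert-butyldimethylsilyl)oxy]-8-hydroxylongipinan-1-one (bromine on the face of the C5 bridge, trans to C3–H)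
Conditions: N-bromosuccinimide, NaHCO3, THF, −78 → 0 °C
Reagents that add atoms: N-bromosuccinimide, BrN1C(=O)CCC1=O
Why: Electrophilic α-bromination of a silyl enol ether; bromine enters C2 from the face of the C5–H bridge because the C10 methyl lies over the other face, which places C2–Br trans to C3–H.

Step 17
Reactants: 20 2-bromo-7-[(tert-butyldimethylsilyl)oxy]-8-hydroxylongipinan-1-one
Product: 21 7-[(tert-butyldimethylsilyl)oxy]-8-hydroxylongipin-2-en-1-one
Conditions: LiBr, Li2CO3, DMF, 120 °C
Reagents that add atoms: none
Why: E2 dehydrobromination: the C3 hydrogen is anti to the C2 bromine, LiBr equilibrates any cis epimer by bromide exchange, and C11 is a bridgehead so no second enolisation or Favorskii path is open. A syn elimination through a Pd(OAc)2-derived or selenium enolate derivative was not chosen because its C2 substituent would have to sit under the C10 methyl.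

Step 18
Reactants: 21 7-[(tert-butyldimethylsilyl)oxy]-8-hydroxylongipin-2-en-1-one
Product: 22 7,8-dihydroxylongipin-2-en-1-one
Conditions: 48% aq. HF/MeCN, rt → 40 °C
Reagents that add atoms: none
Why: Fluoride-induced desilylation of the hindered secondary silyl ether; the enone and the cyclobutane should tolerate dilute HF in acetonitrile.

Step 19
Reactants: 22 7,8-dihydroxylongipin-2-en-1-one; 23 angelic acid
Product: 26 CNP0355097.2 (7,8-bis(angeloyloxy)longipin-2-en-1-one), via angelic 2,4,6-trichlorobenzoic anhydride 24 (not isolated), via C8 mono-angelate 25 (not isolated)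
Conditions: 23 (6 equiv), 2,4,6-Cl3C6H2COCl (6 equiv), Et3N, toluene, rt; then 22, 80 °C
Reagents that add atoms: none
Why: Yamaguchi mixed-anhydride esterification run without a nucleophilic amine catalyst, which would add to the β-carbon and turn the (Z)-ester into the (E)-isomer; the C8 hydroxyl should react first and the neopentylic C7 hydroxyl on heating.

## Compound list

1 | (S)-glycidyl trityl ether, (2S)-2-[(triphenylmethoxy)methyl]oxirane | C1O[C@@H]1COC(c1ccccc1)(c1ccccc1)c1ccccc1 | starting material
2 | (2S)-4-methyl-1-(triphenylmethoxy)pent-4-en-2-ol | C=C(C)C[C@H](O)COC(c1ccccc1)(c1ccccc1)c1ccccc1 | intermediate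
3 | (2S)-2-(benzyloxy)-4-methylpent-4-en-1-yl triphenylmethyl ether | C=C(C)C[C@H](OCc1ccccc1)COC(c1ccccc1)(c1ccccc1)c1ccccc1 | intermediate
4 | (2S)-2-(benzyloxy)-4-methylpent-4-en-1-ol | C=C(C)C[C@H](OCc1ccccc1)CO | intermediate
5 | (2S)-2-(benzyloxy)-4-methylpent-4-enal | C=C(C)C[C@H](OCc1ccccc1)C=O | intermediate
6 | 1-methoxy-2-methyl-1-(trimethylsilyloxy)prop-1-ene (silyl ketene acetal of methyl isobutyrate) | COC(O[Si](C)(C)C)=C(C)C | starting material
7 | methyl (3S,4S)-4-(benzyloxy)-2,2,6-trimethyl-3-[(trimethylsilyl)oxy]hept-6-enoate | COC(=O)C(C)(C)[C@H](O[Si](C)(C)C)[C@@H](OCc1ccccc1)CC(C)=C | intermediate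
8 | methyl (3S,4S)-4-(benzyloxy)-3-hydroxy-2,2,6-trimethylhept-6-enoate | COC(=O)C(C)(C)[C@H](O)[C@@H](OCc1ccccc1)CC(C)=C | intermediate
9 | (3S,4S)-4-(benzyloxy)-3-hydroxy-N-methoxy-N,2,2,6-tetramethylhept-6-enamide | CON(C)C(=O)C(C)(C)[C@H](O)[C@@H](OCc1ccccc1)CC(C)=C | intermediate
10 | (3S,4S)-4-(benzyloxy)-3-[(tert-butyldimethylsilyl)oxy]-N-methoxy-N,2,2,6-tetramethylhept-6-enamide | CON(C)C(=O)C(C)(C)[C@H](O[Si](C)(C)C(C)(C)C)[C@@H](OCc1ccccc1)CC(C)=C | intermediate
11 | (5S,6S)-6-(benzyloxy)-5-[(tert-butyldimethylsilyl)oxy]-4,4,8-trimethylnona-1,8-dien-3-one | C=CC(=O)C(C)(C)[C@H](O[Si](C)(C)C(C)(C)C)[C@@H](OCc1ccccc1)CC(C)=C | intermediate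
12 | (5S,6S)-5-(benzyloxy)-6-[(tert-butyldimethylsilyl)oxy]-3,7,7-trimethylcyclohept-2-en-1-one | C(c1ccccc1)O[C@H]1CC(C)=CC(=O)C(C)(C)[C@@H]1O[Si](C)(C)C(C)(C)C | intermediate
13 | (E)-pent-3-en-2-one | C/C=C/C(C)=O | starting material
14 | (E)-2-[(tert-butyldimethylsilyl)oxy]penta-1,3-diene | C=C(O[Si](C)(C)C(C)(C)C)/C=C/C | intermediate
15 | cis-fused cycloadduct, 5-(benzyloxy)-4,9-bis[(tert-butyldimethylsilyl)oxy]-3,3,7,11-tetramethylbicyclo[5.4.0]undec-9-en-2-one (bicyclic numbering; relative configuration as described in step 11) | C(c1ccccc1)O[C@H]1C[C@@]2(C)CC(O[Si](C)(C)C(C)(C)C)=C[C@@H](C)[C@H]2C(=O)C(C)(C)[C@@H]1O[Si](C)(C)C(C)(C)C | intermediate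
16 | 8-(benzyloxy)-1,7-bis[(tert-butyldimethylsilyl)oxy]longipin-1-en-5-ol | C(c1ccccc1)O[C@H]1C[C@@]2(C)[C@@H]3C(O[Si](C)(C)C(C)(C)C)=C[C@@H](C)[C@H]2[C@]3(O)C(C)(C)[C@@H]1O[Si](C)(C)C(C)(C)C | intermediate
17 | methyl 8-(benzyloxy)-1,7-bis[(tert-butyldimethylsilyl)oxy]longipin-1-en-5-yl oxalate | C(c1ccccc1)O[C@H]1C[C@@]2(C)[C@@H]3C(O[Si](C)(C)C(C)(C)C)=C[C@@H](C)[C@H]2[C@]3(OC(=O)C(=O)OC)C(C)(C)[C@@H]1O[Si](C)(C)C(C)(C)C | intermediate
18 | 8-(benzyloxy)-1,7-bis[(tert-butyldimethylsilyl)oxy]longipin-1-ene | C(c1ccccc1)O[C@H]1C[C@@]2(C)[C@@H]3C(O[Si](C)(C)C(C)(C)C)=C[C@@H](C)[C@H]2[C@@H]3C(C)(C)[C@@H]1O[Si](C)(C)C(C)(C)C | intermediate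
19 | 1,7-bis[(tert-butyldimethylsilyl)oxy]longipin-1-en-8-ol | O[C@H]1C[C@@]2(C)[C@@H]3C(O[Si](C)(C)C(C)(C)C)=C[C@@H](C)[C@H]2[C@@H]3C(C)(C)[C@@H]1O[Si](C)(C)C(C)(C)C | intermediate
20 | 2-bromo-7-[(tert-butyldimethylsilyl)oxy]-8-hydroxylongipinan-1-one | O[C@H]1C[C@@]2(C)[C@@H]3C(=O)[C@@H](Br)[C@@H](C)[C@H]2[C@@H]3C(C)(C)[C@@H]1O[Si](C)(C)C(C)(C)C | intermediate
21 | 7-[(tert-butyldimethylsilyl)oxy]-8-hydroxylongipin-2-en-1-one | O[C@H]1C[C@@]2(C)[C@@H]3C(=O)C=C(C)[C@H]2[C@@H]3C(C)(C)[C@@H]1O[Si](C)(C)C(C)(C)C | intermediate
22 | 7,8-dihydroxylongipin-2-en-1-one | O[C@H]1C[C@@]2(C)[C@@H]3C(=O)C=C(C)[C@H]2[C@@H]3C(C)(C)[C@@H]1O | intermediate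
23 | angelic acid, (Z)-2-methylbut-2-enoic acid | C/C=C(/C)C(=O)O | starting material
24 | (Z)-2-methylbut-2-enoic 2,4,6-trichlorobenzoic anhydride | C/C=C(/C)C(=O)OC(=O)c1c(Cl)cc(Cl)cc1Cl | intermediate
25 | 8-(angeloyloxy)-7-hydroxylongipin-2-en-1-one | C/C=C(/C)C(=O)O[C@H]1C[C@@]2(C)[C@@H]3C(=O)C=C(C)[C@H]2[C@@H]3C(C)(C)[C@@H]1O | intermediate
26 | CNP0355097.2, 7,8-bis(angeloyloxy)longipin-2-en-1-one | C/C=C(/C)C(=O)O[C@H]1C[C@@]2(C)[C@@H]3C(=O)C=C(C)[C@H]2[C@@H]3C(C)(C)[C@@H]1OC(=O)/C(C)=C\C | target

## Step count and least certain steps

Total: 19 steps. Longest linear sequence: 18 steps (steps 1–9 and 11–19, from 1); step 10 is the one-step branch to 14.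

**Step 11 (key step).**
- *Most likely to go wrong:* poor facial selectivity, because the two chairs of 12 expose opposite faces and may lie close in energy. In addition, reaction at the fully substituted C10 is slow, which gives the aluminium Lewis acid time to destroy 14.
- *Fallback (sets out from 12 and 14, returns at 15):* the two bonds are made in separate polar steps instead of one cycloaddition. With catalytic Tf2NH (converted by 14 into the silyl triflimide) in CH2Cl2 at −78 °C, 14 should add through its CH2 terminus to C10 in a Mukaiyama–Michael reaction and pass the silyl group to the ring enolate. This gives (E)-1-[6-(benzyloxy)-3,5-bis[(tert-butyldimethylsilyl)oxy]-1,4,4-trimethylcyclohept-2-en-1-yl]pent-3-en-2-one F1. C10 is then set alone, by a CH2 group attacking a silylated enone with no endo constraint, and the face isomers can be separated at this stage. A second Mukaiyama–Michael addition of the ring silyl enol ether (C4) to the propenyl ketone (C3), with fresh catalyst at −40 °C, closes the ring and moves the silyl group to the C1 oxygen, which is 15 with the same enol ether regiochemistry.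

**Step 12.**
- *Most likely to go wrong:* the excited carbonyl is intercepted by the nearby electron-rich enol ether (Paternò–Büchi addition or charge-transfer decay), or it cleaves at C5–C6 (α-cleavage to a tertiary radical) faster than it takes the C11 hydrogen.
- *Fallback (sets out from 15, returns at 18):* the donor enol ether is replaced by an electron-poor placeholder that still keeps C2 sp2 and C11–H allylic. CsF and PhNTf2 in DME should convert 15 into the enol triflate F2 (the C1 trifluoromethanesulfonate analogue of 15). Irradiation as in step 12 gives the cyclobutanol triflate F3. Acylation as in step 13 gives the oxalate F4, and Bu3SnH as in step 14 gives the deoxygenated enol triflate F5. MeLi then attacks sulfur and frees the lithium enolate, which TBSCl traps on oxygen to give 18.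

**Step 14 (with step 13).**
- *Most likely to go wrong:* incomplete acylation of the crowded bridgehead hydroxyl, and slow C5–O scission to a strained cyclobutyl radical, so that the alcohol is returned.
- *Fallback (sets out from 16, returns at 18):* Barton–McCombie deoxygenation through the alkoxide instead of acylation. KN(SiMe3)2 in THF with CS2 present, then MeI, gives the S-methyl xanthate F6 (CS2 is a smaller electrophile than an acid chloride). Bu3SnH/AIBN then cleaves the C5–O bond from the thiocarbonyl adduct, which fragments more readily than the oxalate.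

**Step 19.**
- *Most likely to go wrong:* incomplete acylation of the neopentylic C7 hydroxyl, and Z→E isomerisation of the angelate on long heating.
- *Fallback (sets out from 22, returns at 26):* the (Z)-alkenes are built after acylation. Diol 22 is esterified with 2-[bis(2,2,2-trifluoroethoxy)phosphoryl]propanoic acid (DCC, DMAP) to the bis(phosphonopropanoate) F7. A Still–Gennari olefination of both phosphonates with acetaldehyde (KN(SiMe3)2, 18-crown-6, THF, −78 °C) should then give the two (Z)-2-methylbut-2-enoates directly.

## Further compounds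

F1 | step 11 | (E)-1-[6-(benzyloxy)-3,5-bis[(tert-butyldimethylsilyl)oxy]-1,4,4-trimethylcyclohept-2-en-1-yl]pent-3-en-2-one | C(c1ccccc1)O[C@H]1C[C@@](C)(CC(=O)/C=C/C)C=C(O[Si](C)(C)C(C)(C)C)C(C)(C)[C@@H]1O[Si](C)(C)C(C)(C)C
F2 | step 12 | enol triflate of the cycloadduct (15 with OSO2CF3 in place of the enol OSi) | C(c1ccccc1)O[C@H]1C[C@@]2(C)CC(OS(=O)(=O)C(F)(F)F)=C[C@@H](C)[C@H]2C(=O)C(C)(C)[C@@H]1O[Si](C)(C)C(C)(C)C
F3 | step 12 | 8-(benzyloxy)-7-[(tert-butyldimethylsilyl)oxy]-5-hydroxylongipin-1-en-1-yl trifluoromethanesulfonate | C(c1ccccc1)O[C@H]1C[C@@]2(C)[C@@H]3C(OS(=O)(=O)C(F)(F)F)=C[C@@H](C)[C@H]2[C@]3(O)C(C)(C)[C@@H]1O[Si](C)(C)C(C)(C)C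
F4 | step 12 | methyl oxalate of F3 at the C5 oxygen | C(c1ccccc1)O[C@H]1C[C@@]2(C)[C@@H]3C(OS(=O)(=O)C(F)(F)F)=C[C@@H](C)[C@H]2[C@]3(OC(=O)C(=O)OC)C(C)(C)[C@@H]1O[Si](C)(C)C(C)(C)C
F5 | step 12 | 8-(benzyloxy)-7-[(tert-butyldimethylsilyl)oxy]longipin-1-en-1-yl trifluoromethanesulfonate | C(c1ccccc1)O[C@H]1C[C@@]2(C)[C@@H]3C(OS(=O)(=O)C(F)(F)F)=C[C@@H](C)[C@H]2[C@@H]3C(C)(C)[C@@H]1O[Si](C)(C)C(C)(C)C
F6 | step 14 | O-[8-(benzyloxy)-1,7-bis[(tert-butyldimethylsilyl)oxy]longipin-1-en-5-yl] S-methyl dithiocarbonate | C(c1ccccc1)O[C@H]1C[C@@]2(C)[C@@H]3C(O[Si](C)(C)C(C)(C)C)=C[C@@H](C)[C@H]2[C@]3(OC(=S)SC)C(C)(C)[C@@H]1O[Si](C)(C)C(C)(C)C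
F7 | step 19 | 7,8-bis{2-[bis(2,2,2-trifluoroethoxy)phosphoryl]propanoyloxy}longipin-2-en-1-one (mixture at the two phosphorus-bearing carbons) | CC(P(=O)(OCC(F)(F)F)OCC(F)(F)F)C(=O)O[C@H]1C[C@@]2(C)[C@@H]3C(=O)C=C(C)[C@H]2[C@@H]3C(C)(C)[C@@H]1OC(=O)C(C)P(=O)(OCC(F)(F)F)OCC(F)(F)F
A1 | alternative 1 | 7-diazo-4-methyl-8-(propan-2-ylidene)bicyclo[3.2.1]octane-3,6-dione 3-ethylene ketal | [N-]=[N+]=C1C(=O)[C@H]2[C@H](C)C3(OCCO3)C[C@@H]1C2=C(C)C
A2 | alternative 1 | methyl 4-methyl-7-(propan-2-ylidene)bicyclo[3.1.1]heptane-6-carboxylate 3-ethylene ketal | COC(=O)[C@H]1[C@@H]2CC3(OCCO3)[C@@H](C)[C@H]1C2=C(C)C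
A3 | alternative 2 | 2,6-dimethyl-6-(4-methyl-3-oxopent-4-en-1-yl)bicyclo[3.1.1]hept-2-en-7-one | C=C(C)C(=O)CC[C@@]1(C)[C@@H]2CC=C(C)[C@H]1C2=O
A4 | alternative 2 | 5-hydroxylongipin-2-en-7-one (tricyclic aldol, tertiary cyclobutanol bridged by the new cycloheptanone) | C1C[C@@]2(C)[C@@H]3CC=C(C)[C@H]2[C@]3(O)C(C)(C)C1=O
A5 | alternative 3 | methyl 9-acetyl-1,5,5-trimethyl-4-oxo-7-azabicyclo[4.2.1]nonane-8-carboxylate | C1C[C@@]2(C)[C@H](C(=O)OC)N[C@@H](C(C)(C)C1=O)[C@@H]2C(C)=O
A6 | alternative 3 | methyl 8-acetyl-1,5,5-trimethyl-4-oxobicyclo[4.1.1]octane-7-carboxylate | C1C[C@@]2(C)[C@H](C(=O)OC)[C@@H](C(C)(C)C1=O)[C@@H]2C(C)=O
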